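You asked for a quick number, and I began from what cannot happen here: L cannot stay for good at the share its equilibrium constants give it, since the step into J2 runs one way and the J that enters it does not come back.

J 20 mM; time 15 d

    J ⇌ L (K1 = 3.9, k1 = 0.63 h⁻¹)
    L ⇌ E (K2 = 0.41, k2 = 0.0040 h⁻¹)
    E ⇌ X (K3 = 0.80, k3 = 0.030 h⁻¹)
    X ⇌ J (k4 = 0.020 h⁻¹)
    L ⇌ Z (K5 = 8.4, k5 = 0.055 h⁻¹)
    2 J → J2 (k6 = 4.4 M⁻¹ h⁻¹)

- how much of the J has reacted by 15 d
- how much L there is at 15 d, in percent of the J charged
- how much Z there is at 15 d, in percent of the J charged
- amount of L if the flask were left three thousand times as long, in percent of the J charged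

- in percentages every species weighs as the J in it: one J2 counts as two
- two of one species on the left: rate k times its square, two consumed each time
- run time (flask): 15 d

The relaxation half-lives of 2.10 d for L and E and 0.634 d for X and J are short against 15 d, so I took the monomers to stand by then in the ratios of their constants, a pre-equilibrium. J then held 2.47% of the monomer, and I carried one number, L's share of the monomer, the fraction of the J units outside J2 that sit as L: 9.62%.

That left the fraction lost to J2. At the start J passed into L 3.6 times as fast as into J2, and I replaced the falling J by its mean, half the charge, which gave 12.3% against 11.8% from the exact curve of a J that falls to nothing. Step 1 is faster than step 5, so J and L then drained together into Z, which added 6.45% and made 18.7% in J2.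

My reckoning therefore gave conversion 98.0%, L 7.82% and Z 65.7%. Beyond that, the reciprocal of the monomer fraction climbs by 0.00257 d⁻¹, so after 45000 d L came to 0.0823%.

The forecast gave 98.1%, 7.5%, 62.5% and 0.082%, on the ground that “the irreversible dimerisation slowly consumes the equilibrated monomer by second-order decay”; we parted chiefly on Z.

The flask gave 98.0%, 7.64%, 64.8% and 0.0824%. It held 19.9% as J2 at 15.0 d, and L's share of what stood outside J2 makes 7.71% of L there. The flask charged with 12 mM of J held 13.2% as J2 at 15.0 d, so the same share makes 8.35%, and that flask held 8.31% as L.

All constants are assumed; the flask was simulated.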